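**Retrosynthetic overview**
Gancaonin J ⇒ (removal of three MOM groups) tris-MOM dihydrochalcone ⇒ cut the CH2–CH2 bond between the ketone α-carbon and the benzylic carbon of ring B ⇒ a ring-A methyl ketone plus a ring-B benzylic alcohol, joined by Ir-catalysed hydrogen-borrowing alkylation (dehydrogenation, aldol condensation and conjugate transfer hydrogenation in one operation, water as the only by-product).
Enabling feature: the aryl ketone C=O on C1' of ring A acidifies its CH3 (the future Cα), and the benzylic carbon para to the ring-B oxygen can be shuttled alcohol → aldehyde → CH2 by a metal hydride; the two prenyl C=C bonds on C3'/C5' are isolated trisubstituted alkenes that a polarised Ir–H should not reduce, so the saturated chain is reached without a separate reduction.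
Ring-A ketone ⇒ double Suzuki–Miyaura prenylation at C3'/C5' ⇒ 3,5-diiodide ⇒ 2,4-dihydroxyacetophenone (C3 and C5 are its only positions ortho/para to the two OH groups).
No ring is formed in the route: both benzene rings are bought (2,4-dihydroxyacetophenone, 4-hydroxybenzyl alcohol).

Key step: step 5

Remark: the target has no stereogenic element (no stereocentre, both alkenes end in CMe2), so the single-enantiomer requirement imposes no stereochemical task; the only stereodescriptor in the route is the E geometry of a transient enone.

Step 1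
Reactants: 1 2,4-dihydroxyacetophenone
Product: 2 1-(2,4-dihydroxy-3,5-diiodophenyl)ethan-1-one
Conditions: NIS (2.1 equiv), p-TsOH·H2O (10 mol %), MeCN, 0 °C → rt
Reagents that add atoms: N-iodosuccinimide, O=C1CCC(=O)N1I
Why: Electrophilic aromatic iodination; C3 and C5 are the only positions ortho/para to the two hydroxyl groups, while C6 is meta to both and deactivated by the acetyl group, so iodination should stop at the 3,5-diiodide.

Step 2
Reactants: 2 1-(2,4-dihydroxy-3,5-diiodophenyl)ethan-1-one
Product: 3 1-[3,5-diiodo-2,4-bis(methoxymethoxy)phenyl]ethan-1-one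
Conditions: NaH (2.3 equiv), MOMCl (2.6 equiv), DMF, 0 °C → rt
Reagents that add atoms: chloromethyl methyl ether (MOMCl), COCCl
Why: Williamson-type O-alkylation of the two sodium phenoxides (far more acidic than the methyl ketone, so only oxygen is alkylated), which also caps the chelated 2-OH and gives base-stable ethers for the next three steps.

Step 3
Reactants: 3 1-[3,5-diiodo-2,4-bis(methoxymethoxy)phenyl]ethan-1-one; 4 prenylboronic acid pinacol ester (2.6 equiv)
Product: 5 1-[2,4-bis(methoxymethoxy)-3,5-bis(3-methylbut-2-en-1-yl)phenyl]ethan-1-one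
Conditions: Pd-PEPPSI-IPent (4 mol %), 5 M aq. KOH (5 equiv), THF, 70 °C
Reagents that add atoms: none
Why: Double sp2–sp3 Suzuki–Miyaura coupling of the aryl iodides with the prenylboronate; the bulky NHC–Pd catalyst is the known system for α-selective (linear, unrearranged prenyl) coupling of 3,3-disubstituted allylboronates and tolerates ortho-flanked halides, and the MOM ethers are stable to the base.

Step 4
Reactants: 6 4-hydroxybenzyl alcohol
Product: 7 [4-(methoxymethoxy)phenyl]methanol
Conditions: MOMCl (1.1 equiv), K2CO3 (1.5 equiv), acetone, 0 °C → rt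
Reagents that add atoms: chloromethyl methyl ether (MOMCl), COCCl
Why: Chemoselective phenol O-alkylation, since carbonate deprotonates only the phenol (pKa about 10) and leaves the benzylic alcohol free as the hydrogen donor and electrophile precursor of the key step.

Step 5
Reactants: 5 1-[2,4-bis(methoxymethoxy)-3,5-bis(3-methylbut-2-en-1-yl)phenyl]ethan-1-one; 7 [4-(methoxymethoxy)phenyl]methanol (1.3 equiv)
Product: 10 1-[2,4-bis(methoxymethoxy)-3,5-bis(3-methylbut-2-en-1-yl)phenyl]-3-[4-(methoxymethoxy)phenyl]propan-1-one, via 4-(methoxymethoxy)benzaldehyde 8 (not isolated), via tris-MOM chalcone 9 (not isolated)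
Conditions: [Cp*IrCl2]2 (2 mol %), KOH (30 mol %), toluene, 110 °C, sealed tube, Ar
Reagents that add atoms: none
Why: Hydrogen-borrowing (hydrogen-autotransfer) α-alkylation: the Cp*Ir alkoxide of 7 undergoes β-hydride elimination to aldehyde 8 and an Ir hydride, KOH-mediated Claisen–Schmidt condensation of the enolate of methyl ketone 5 with 8 forms the new Cα–Cβ bond as E-enone 9, and the Ir hydride returns the borrowed hydrogen by conjugate reduction of 9 to give 10 with water as the only by-product. The closest known reaction type is the iridium-catalysed α-alkylation of aryl methyl ketones with benzylic alcohols. No ring is closed and no stereocentre is created, and the E geometry of transient 9 is erased on reduction. The selectivity needed is reduction of the conjugated C=C in the presence of two prenyl C=C bonds and the aryl ketone: the nucleophilic Ir hydride adds to the electron-poor enone β-carbon, the isolated electron-rich trisubstituted prenyl alkenes are not acceptors, and any ketone reduction is reversible on the same catalyst. Mono-alkylation is secured because the product α-CH2 is more hindered and a second condensation would have to form a tetrasubstituted enone, and the three MOM caps exclude flavanone formation and phenoxide deactivation of either partner.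

Step 6
Reactants: 10 1-[2,4-bis(methoxymethoxy)-3,5-bis(3-methylbut-2-en-1-yl)phenyl]-3-[4-(methoxymethoxy)phenyl]propan-1-one
Product: 11 Gancaonin J
Conditions: 3 M aq. HCl, MeOH, 45 °C, short reaction time with monitoring
Reagents that add atoms: none
Why: Acid-catalysed acetal cleavage (methanolysis of the three aryl MOM ethers to dimethoxymethane) should release the phenols, with dilute acid and mild temperature chosen so that the prenyl alkenes ortho to the new phenols are not protonated.

**Compound list**
1 | 2,4-dihydroxyacetophenone | CC(=O)c1ccc(O)cc1O | starting material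
2 | 1-(2,4-dihydroxy-3,5-diiodophenyl)ethan-1-one | CC(=O)c1cc(I)c(O)c(I)c1O | intermediate
3 | 1-[3,5-diiodo-2,4-bis(methoxymethoxy)phenyl]ethan-1-one | CC(=O)c1cc(I)c(OCOC)c(I)c1OCOC | intermediate
4 | prenylboronic acid pinacol ester, 4,4,5,5-tetramethyl-2-(3-methylbut-2-en-1-yl)-1,3,2-dioxaborolane | CC(C)=CCB1OC(C)(C)C(C)(C)O1 | starting material
5 | 1-[2,4-bis(methoxymethoxy)-3,5-bis(3-methylbut-2-en-1-yl)phenyl]ethan-1-one | CC(=O)c1cc(CC=C(C)C)c(OCOC)c(CC=C(C)C)c1OCOC | intermediate
6 | 4-hydroxybenzyl alcohol | OCc1ccc(O)cc1 | starting material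
7 | [4-(methoxymethoxy)phenyl]methanol | COCOc1ccc(CO)cc1 | intermediate
8 | 4-(methoxymethoxy)benzaldehyde (formed in the flask in step 5) | COCOc1ccc(C=O)cc1 | intermediate
9 | (E)-1-[2,4-bis(methoxymethoxy)-3,5-bis(3-methylbut-2-en-1-yl)phenyl]-3-[4-(methoxymethoxy)phenyl]prop-2-en-1-one, tris-MOM chalcone (formed in the flask in step 5) | CC(C)=CCc1cc(C(=O)/C=C/c2ccc(OCOC)cc2)c(OCOC)c(CC=C(C)C)c1OCOC | intermediate
10 | 1-[2,4-bis(methoxymethoxy)-3,5-bis(3-methylbut-2-en-1-yl)phenyl]-3-[4-(methoxymethoxy)phenyl]propan-1-one | CC(C)=CCc1cc(C(=O)CCc2ccc(OCOC)cc2)c(OCOC)c(CC=C(C)C)c1OCOC | intermediate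
11 | Gancaonin J, 1-[2,4-dihydroxy-3,5-bis(3-methylbut-2-en-1-yl)phenyl]-3-(4-hydroxyphenyl)propan-1-one | CC(C)=CCc1cc(C(=O)CCc2ccc(O)cc2)c(O)c(CC=C(C)C)c1O | target

**Step count and risks**
Total step count: 6. Longest linear sequence: 5 (steps 1, 2, 3, 5, 6); step 4 is a one-step side branch.

Step 5 (key step). What may go wrong: over-reduction of the aryl ketone by the excess hydrogen donor, a stalled aldol condensation between the two electron-rich partners, or hydride-mediated migration of the prenyl double bonds into conjugation. Fallback, setting out from 5 and 7 and returning at 10: alcohol 7 is oxidised with MnO2 (CH2Cl2, rt) to 4-(methoxymethoxy)benzaldehyde 8, now isolated. Claisen–Schmidt condensation of 5 with 8 (KOH, EtOH, rt) gives tris-MOM chalcone 9, now isolated. Chemoselective 1,4-reduction of the enone with catalytic copper hydride ([(Ph3P)CuH]6, PMHS, toluene, rt, fluoride work-up) then gives 10, since copper hydride does not touch isolated trisubstituted alkenes. This sequence makes no compound outside the compound list (entry F0).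

Step 3. What may go wrong: allyl transposition during transmetalation and reductive elimination (γ-coupling, which would install 1,1-dimethylallyl groups), sluggish coupling at the doubly ortho-flanked C3 position, or protodeiodination. Fallback, setting out from 1 and returning at 5: 1 is C-prenylated twice as its phenoxide with prenyl bromide in 10 % aq. KOH (0 °C → rt); water favours C- over O-alkylation, and C3 and C5 are the only nucleophilic ring carbons. 1-[2,4-Dihydroxy-3,5-bis(3-methylbut-2-en-1-yl)phenyl]ethan-1-one F1 is separated by chromatography from mono- and O-prenylated congeners, and bis-MOM protection of F1 (NaH, MOMCl, DMF) gives 5. This avoids allyl–palladium chemistry at the price of a separation that is expected to be less efficient.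

Step 6. What may go wrong: acid-promoted addition of the freed ortho-phenols to the prenyl double bonds (cyclisation to 2,2-dimethylchromans) or hydration of the prenyl groups before all three acetals are cleaved. Fallback, setting out from 2 and 6 and returning at 11: the MOM ethers are replaced throughout by fluoride-labile SEM ethers.
- 2 with NaH and SEMCl (DMF) gives 1-[3,5-diiodo-2,4-bis{[2-(trimethylsilyl)ethoxy]methoxy}phenyl]ethan-1-one F2.
- Double Suzuki–Miyaura prenylation of F2 with 4 under the conditions of step 3 gives 1-[3,5-bis(3-methylbut-2-en-1-yl)-2,4-bis{[2-(trimethylsilyl)ethoxy]methoxy}phenyl]ethan-1-one F3.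
- 6 with SEMCl and K2CO3 (acetone) gives (4-{[2-(trimethylsilyl)ethoxy]methoxy}phenyl)methanol F4.
- Hydrogen-borrowing alkylation of F3 with F4 under the conditions of step 5 proceeds via transient 4-{[2-(trimethylsilyl)ethoxy]methoxy}benzaldehyde F5 and the transient tris-SEM chalcone F6, and gives the tris-SEM dihydrochalcone F7.
- TBAF (excess) in THF/DMPU at 60 °C then removes all three SEM groups by fluoride-induced fragmentation under non-acidic conditions, giving 11.

**Further compounds**
F0 | step 5 | none | none
F1 | step 3 | 1-[2,4-dihydroxy-3,5-bis(3-methylbut-2-en-1-yl)phenyl]ethan-1-one | CC(=O)c1cc(CC=C(C)C)c(O)c(CC=C(C)C)c1O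
F2 | step 6 | 1-[3,5-diiodo-2,4-bis{[2-(trimethylsilyl)ethoxy]methoxy}phenyl]ethan-1-one | CC(=O)c1cc(I)c(OCOCC[Si](C)(C)C)c(I)c1OCOCC[Si](C)(C)C
F3 | step 6 | 1-[3,5-bis(3-methylbut-2-en-1-yl)-2,4-bis{[2-(trimethylsilyl)ethoxy]methoxy}phenyl]ethan-1-one | CC(=O)c1cc(CC=C(C)C)c(OCOCC[Si](C)(C)C)c(CC=C(C)C)c1OCOCC[Si](C)(C)C
F4 | step 6 | (4-{[2-(trimethylsilyl)ethoxy]methoxy}phenyl)methanol | OCc1ccc(OCOCC[Si](C)(C)C)cc1
F5 | step 6 | 4-{[2-(trimethylsilyl)ethoxy]methoxy}benzaldehyde | O=Cc1ccc(OCOCC[Si](C)(C)C)cc1
F6 | step 6 | (E)-1-[3,5-bis(3-methylbut-2-en-1-yl)-2,4-bis{[2-(trimethylsilyl)ethoxy]methoxy}phenyl]-3-(4-{[2-(trimethylsilyl)ethoxy]methoxy}phenyl)prop-2-en-1-one | CC(C)=CCc1cc(C(=O)/C=C/c2ccc(OCOCC[Si](C)(C)C)cc2)c(OCOCC[Si](C)(C)C)c(CC=C(C)C)c1OCOCC[Si](C)(C)C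
F7 | step 6 | 1-[3,5-bis(3-methylbut-2-en-1-yl)-2,4-bis{[2-(trimethylsilyl)ethoxy]methoxy}phenyl]-3-(4-{[2-(trimethylsilyl)ethoxy]methoxy}phenyl)propan-1-one | CC(C)=CCc1cc(C(=O)CCc2ccc(OCOCC[Si](C)(C)C)cc2)c(OCOCC[Si](C)(C)C)c(CC=C(C)C)c1OCOCC[Si](C)(C)C
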